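The constants used here are made up; the rest is arithmetic.

Millimolar per second is the unit of both steps that consume the substrate, so their quotient has no unit.

    substrate + rival reagent → side product (k1 = 0.279 M⁻¹ s⁻¹)
    solid reagent ⇌ partner, rate k2*(cs2 - [partner]) while solid is left; crystals form when [partner] > cs2 (cs2 = 13 mM, k2 = 0.00630 s⁻¹)
    substrate + partner → target (k3 = 0.176 M⁻¹ s⁻¹)

substrate 16 mM; rival reagent 20.8 mM; solid reagent 24.0 mM; time 3.0 min

- given per volume of solution although it is solid: solid reagent
- at the start none of the solid reagent is in solution
- run time (flask): 3.0 min

- the target standing at 3.0 min, as a percentage of the substrate charged
- the change that raises the amount of target at 3.0 min, in percent of the substrate charged most ("none" if none brings more than 2 percentage points) (south-east / west / north / none)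
- amount of target at 3.0 min, in percent of the substrate charged, after south-east

- south-east: doubling the solubility in step 2, all else as stated
- west: doubling the dissolution coefficient of step 2, all else as stated
- north: doubling the amount of rival reagent, all else as stated

*What does the substrate choose between?* The partner or the rival reagent. At any moment, the target made per side product made is the target step's constant times the partner, over the side step's constant times the rival reagent. That is a selectivity factor: the substrate cancels from it, but the factor still moves during the run as the partner and the rival reagent change.

*Which partner do you use?* My own reckoning takes dissolution into empty solution, a rising exponential towards solubility, whose mean over the run is 5.22 mM. With the rival reagent as charged, the run-mean selectivity factor is 0.158.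

*And the target?* Its share of the substrate consumed, times the part consumed at both first-order rates, gives 9.60%.

*The changes?* South-east doubles the mean partner and gives 18.0%. West gives 14.0%, so I choose south-east.

*Does the solid last in south-east?* Standing partner plus partner used comes to about 20.5 mM, less than the 24.0 mM charged.

The forecast, lower than my figure, gives 8.5%, south-east and 15.9%, arguing that “Doubling solubility doubles the supply rate”.

The simulation gives 8.51%, south-east with 7.5 percentage points against 4.3 points for west, and 16.0%, so the forecast stands on all three.

In this flask at 3.00 min, target over side product reads 0.163, beside the factor of 0.158. The forecast's y is tied to the time: the answer has moved 5 points at 4.73 min. In the neighbour flask with 5.2 mM of rival reagent, the same mean partner gives a factor of 0.634 and a reckoned target of 13.5%. That neighbour's run gives 12.1% target and 16.2% side product, a reading of 0.748.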